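**Retrosynthetic overview**

1. Endgame on the closed tricycle: 13,14-epoxide (peracid, anti to O12), 3,4-epoxide (C2-hydroxyl-directed), C6–Cl from a C6 carbinol with inversion; O12 is unmasked last.
2. Ring B (ten-membered) is closed last by ring-closing metathesis at C3=C4 (Z) between a C2 vinyl carbinol and a C5 buta-1,3-dien-2-yl unit.
3. Key step: the C8–O bond is made by a boronate-directed oxa-Michael addition to a γ-hydroxybutenolide, which creates the C8 tertiary carbinol and C17 and turns the butenolide into the hydroxy lactone.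
4. The butenolide (ring C, C7 from (S)-glycidate) is joined to ring A through C8–C9 by a Nozaki–Hiyama–Kishi coupling.
5. Ring order: A (asymmetric Diels–Alder, sets C1 and C10) → C (preformed butenolide, saturated in the key step) → B (metathesis).

**Conventions and assumptions**

- Briarane numbering is used for every intermediate: C1–C10 is the ten-membered ring; C1 and C10–C14 form the six-membered ring; C15 is the methyl on C1, C16 the methylene on C5, C20 the methyl on C11; C17 (on C8) carries methyl C18 and carbonyl C19, which is lactonised to O7.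
- RA = (1S,2S,5S,6R)-5-(tert-butyldimethylsilyloxy)-2,6-dimethyl-2-[(1R)-1-(triethylsilyloxy)prop-2-en-1-yl]cyclohex-3-en-1-yl (ring A with C2 and its vinyl group).
- (salen)CrSbF6 = hexafluoroantimonate of trivalent chromium bound to the dianion of N,N′-bis(3,5-di-tert-butylsalicylidene)cyclohexane-1,2-diamine.
- Assumption: the enantiomer named for each chiral catalyst, ligand or reagent (steps 1, 2, 16) is the one taken to give the drawn sense; if induction proves opposite, its mirror image is used.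
- Assumption: the tartrate butadienylboronate of step 16 is made fresh from diisopropyl D-tartrate, as the allyl analogues are.

**Route**

Step 1
Reactants: 1 ethyl (2E)-3-methyl-4-oxobut-2-enoate; 2 (1E)-3-(tert-butyldimethylsilyloxy)-N,N-dimethylbuta-1,3-dien-1-amine
Product: 4 ethyl (1S,2S)-2-formyl-2-methyl-5-oxocyclohex-3-ene-1-carboxylate, via amino silyl enol ether cycloadduct 3 (not isolated)
Conditions: (R,R)-(salen)CrSbF6 (5 mol %), 4 Å MS, CH2Cl2, −40 °C; then 0.1 M aq. HCl, THF, 0 °C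
Reagents that add atoms: none
Why: Catalytic enantioselective Diels–Alder reaction of an α-substituted enal with a 1-amino-3-siloxydiene: the chromium Lewis acid binds the formyl group, the nucleophilic diene terminus (C11) bonds to C10 (β to the aldehyde), the catalyst sets the C1 quaternary centre, the (E)-dienophile fixes C2 and C9 trans, and acid then hydrolyses the silyl enol ether and eliminates dimethylamine to the enone.

Step 2
Reactants: 4 ethyl (1S,2S)-2-formyl-2-methyl-5-oxocyclohex-3-ene-1-carboxylate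
Product: 6 ethyl (1S,2S)-2-methyl-5-oxo-2-[(1R)-1-(triethylsilyloxy)prop-2-en-1-yl]cyclohex-3-ene-1-carboxylate, via vinyl carbinol 5 (not isolated)
Conditions: Zn(CH=CH2)2 (1.5 equiv), (+)-3-exo-morpholinoisoborneol (10 mol %), toluene, −20 °C; then Et3SiOTf, 2,6-lutidine, −20 → 0 °C
Reagents that add atoms: divinylzinc (C=C[Zn]C=C); triethylsilyl trifluoromethanesulfonate (CC[Si](CC)(CC)OS(=O)(=O)C(F)(F)F)
Why: Amino-alcohol-catalysed addition of a vinylzinc reagent to the neopentyl aldehyde (ketone, enone and ester do not react) puts vinyl on the Re face under ligand control and sets C2 (R here, the target configuration), and silylation in the same flask stops lactonisation onto the C9 ester.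

Step 3
Reactants: 6 ethyl (1S,2S)-2-methyl-5-oxo-2-[(1R)-1-(triethylsilyloxy)prop-2-en-1-yl]cyclohex-3-ene-1-carboxylate
Product: 8 ethyl (1S,2S,6R)-2,6-dimethyl-5-oxo-2-[(1R)-1-(triethylsilyloxy)prop-2-en-1-yl]cyclohex-3-ene-1-carboxylate, via C11-epimeric methyl ketone 7 (not isolated)
Conditions: LDA (1.1 equiv), THF, −78 °C; MeI (1.0 equiv); then LDA (1.2 equiv), −78 °C; then AcOH, THF, −78 °C
Reagents that add atoms: iodomethane (CI)
Why: Kinetic α′-enolate alkylation of the cyclohexenone (LDA takes the ketone α′-proton at C11, not the ester α-proton) followed by re-enolisation and kinetic protonation: allylic 1,2-strain with the C11 methyl turns the C10 ester axial on the β face, so the proton enters from the α face and leaves Me-20 β (cis to C9), the epimer that the alkylation itself disfavours.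

Step 4
Reactants: 8 ethyl (1S,2S,6R)-2,6-dimethyl-5-oxo-2-[(1R)-1-(triethylsilyloxy)prop-2-en-1-yl]cyclohex-3-ene-1-carboxylate
Product: 9 ethyl (1S,2S,5S,6R)-5-hydroxy-2,6-dimethyl-2-[(1R)-1-(triethylsilyloxy)prop-2-en-1-yl]cyclohex-3-ene-1-carboxylate
Conditions: NaBH4, CeCl3·7H2O, MeOH, −78 °C
Reagents that add atoms: none
Why: Luche 1,2-reduction of the enone: hydride reaches C12 from the α face, away from the β-oriented C11 methyl and C10 ester, giving the 12β allylic alcohol without touching the ester or epimerising C11.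

Step 5
Reactants: 9 ethyl (1S,2S,5S,6R)-5-hydroxy-2,6-dimethyl-2-[(1R)-1-(triethylsilyloxy)prop-2-en-1-yl]cyclohex-3-ene-1-carboxylate
Product: 10 ethyl (1S,2S,5S,6R)-5-(tert-butyldimethylsilyloxy)-2,6-dimethyl-2-[(1R)-1-(triethylsilyloxy)prop-2-en-1-yl]cyclohex-3-ene-1-carboxylate
Conditions: tBuMe2SiOTf, 2,6-lutidine, CH2Cl2, −78 → 0 °C
Reagents that add atoms: tert-butyldimethylsilyl trifluoromethanesulfonate (CC(C)(C)[Si](C)(C)OS(=O)(=O)C(F)(F)F)
Why: Silyl ether formation on the only free hydroxyl gives a bulky, non-directing group on O12 that later steers the 13,14-epoxidation to the opposite face and is removed last.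

Step 6
Reactants: 10 ethyl (1S,2S,5S,6R)-5-(tert-butyldimethylsilyloxy)-2,6-dimethyl-2-[(1R)-1-(triethylsilyloxy)prop-2-en-1-yl]cyclohex-3-ene-1-carboxylate
Product: 11 (1S,2S,5S,6R)-5-(tert-butyldimethylsilyloxy)-2,6-dimethyl-2-[(1R)-1-(triethylsilyloxy)prop-2-en-1-yl]cyclohex-3-ene-1-carbaldehyde
Conditions: iBu2AlH (1.1 equiv), CH2Cl2, −78 °C; Rochelle salt work-up
Reagents that add atoms: none
Why: Low-temperature half-reduction of the ethyl ester stops at the aluminium hemiacetal and gives the C9 aldehyde on work-up, with the silyl ethers intact and no base present to epimerise C10.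

Step 7
Reactants: 12 methyl (2S)-oxirane-2-carboxylate
Product: 13 methyl (2S)-2-hydroxy-3-[(4-methoxybenzyl)oxy]propanoate
Conditions: 4-MeOC6H4CH2OH, BF3·OEt2 (5 mol %), CH2Cl2, 0 °C
Reagents that add atoms: 4-methoxybenzyl alcohol (COc1ccc(CO)cc1)
Why: Lewis-acid-catalysed epoxide opening of the glycidic ester occurs at the unhindered terminal carbon (future C6) and leaves the stereocentre (future C7) untouched.

Step 8
Reactants: 13 methyl (2S)-2-hydroxy-3-[(4-methoxybenzyl)oxy]propanoate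
Product: 14 methyl (2S)-3-[(4-methoxybenzyl)oxy]-2-(propanoyloxy)propanoate
Conditions: EtCOCl, pyridine, DMAP (cat.), CH2Cl2, 0 °C
Reagents that add atoms: propanoyl chloride (CCC(=O)Cl)
Why: Simple O-acylation of the secondary alcohol installs C17–C19 (with Me-18) on O7.

Step 9
Reactants: 14 methyl (2S)-3-[(4-methoxybenzyl)oxy]-2-(propanoyloxy)propanoate
Product: 15 (5S)-4-hydroxy-5-{[(4-methoxybenzyl)oxy]methyl}-3-methylfuran-2(5H)-one
Conditions: LiHMDS (2.2 equiv), THF, −78 → 0 °C; then 1 M HCl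
Reagents that add atoms: none
Why: Dieckmann condensation: the propanoate enolate attacks the neighbouring methyl ester (five-membered ring) to give the 3-methyltetronic acid, and the cold lithium amide conditions preserve C7.

Step 10
Reactants: 15 (5S)-4-hydroxy-5-{[(4-methoxybenzyl)oxy]methyl}-3-methylfuran-2(5H)-one
Product: 16 (2S)-2-{[(4-methoxybenzyl)oxy]methyl}-4-methyl-5-oxo-2,5-dihydrofuran-3-yl trifluoromethanesulfonate
Conditions: Tf2O, iPr2NEt, CH2Cl2, −78 °C
Reagents that add atoms: trifluoromethanesulfonic anhydride (O=S(=O)(OS(=O)(=O)C(F)(F)F)C(F)(F)F)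
Why: O-Triflation of the acidic vinylogous acid gives the alkenyl triflate that serves as the C8 nucleophile precursor.

Step 11
Reactants: 11 (1S,2S,5S,6R)-5-(tert-butyldimethylsilyloxy)-2,6-dimethyl-2-[(1R)-1-(triethylsilyloxy)prop-2-en-1-yl]cyclohex-3-ene-1-carbaldehyde; 16 (2S)-2-{[(4-methoxybenzyl)oxy]methyl}-4-methyl-5-oxo-2,5-dihydrofuran-3-yl trifluoromethanesulfonate
Product: 17 (5R)-4-[(R)-hydroxy(RA)methyl]-5-{[(4-methoxybenzyl)oxy]methyl}-3-methylfuran-2(5H)-one
Conditions: CrCl2 (4 equiv), NiCl2 (2 mol %), DMF/THF, 25 °C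
Reagents that add atoms: none
Why: Nozaki–Hiyama–Kishi coupling: nickel inserts into the activated alkenyl triflate, the alkenylchromium adds only to the aldehyde (lactone and silyl ethers survive), and Felkin–Anh attack anti to the quaternary C1 sets C9 (R).

Step 12
Reactants: 17 (5R)-4-[(R)-hydroxy(RA)methyl]-5-{[(4-methoxybenzyl)oxy]methyl}-3-methylfuran-2(5H)-one
Product: 19 (3R,4R,5S)-4-hydroxy-4-[(R)-hydroxy(RA)methyl]-5-{[(4-methoxybenzyl)oxy]methyl}-3-methyloxolan-2-one, via cyclic phenylboronate 18 (not isolated)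
Conditions: PhB(OH)2 (1.5 equiv), quinuclidine (20 mol %), 4 Å MS, toluene, 40 °C; then H2O2, aq. NaHCO3, THF, 0 °C
Reagents that add atoms: phenylboronic acid (OB(O)c1ccccc1)
Why: Proposed new method: boronic-acid-hemiester-directed oxa-Michael addition to a tetrasubstituted (α-methyl, β,β-disubstituted) butenolide; the C9 hydroxyl condenses with PhB(OH)2, the amine turns the hemiester into a tetracoordinate boronate whose B–OH oxygen adds 5-exo to C8 on the face fixed by allylic 1,3-strain (H-9 eclipses C8=C17 next to Me-18), which gives the 8,9-erythro dioxaborolane and so the C8 tertiary carbinol; the enolate is protonated at C17 and equilibrates under the amine to the epimer with Me-18 trans to the bulky C9 branch; peroxide then frees the diol; the closest known reaction is the amine-catalysed oxa-Michael addition of boronic acid hemiesters to γ-hydroxy-α,β-enones, not yet shown for tetrasubstituted butenolides or for forming a tertiary carbinol.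

Step 13
Reactants: 19 (3R,4R,5S)-4-hydroxy-4-[(R)-hydroxy(RA)methyl]-5-{[(4-methoxybenzyl)oxy]methyl}-3-methyloxolan-2-one
Product: 20 (3R,4R,5S)-4-[(R)-acetoxy(RA)methyl]-4-hydroxy-5-{[(4-methoxybenzyl)oxy]methyl}-3-methyloxolan-2-one
Conditions: Ac2O, pyridine, DMAP (cat.), CH2Cl2, 0 °C
Reagents that add atoms: acetic anhydride (CC(=O)OC(C)=O)
Why: Acetylation takes the secondary C9 hydroxyl and leaves the hindered tertiary C8 hydroxyl free, which also blocks any lactone migration to O9.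

Step 14
Reactants: 20 (3R,4R,5S)-4-[(R)-acetoxy(RA)methyl]-4-hydroxy-5-{[(4-methoxybenzyl)oxy]methyl}-3-methyloxolan-2-one
Product: 21 (3R,4R,5S)-4-[(R)-acetoxy(RA)methyl]-4-hydroxy-5-(hydroxymethyl)-3-methyloxolan-2-one
Conditions: DDQ, CH2Cl2/pH 7 buffer, 0 °C
Reagents that add atoms: none
Why: Oxidative cleavage of the 4-methoxybenzyl ether is orthogonal to both silyl ethers, the acetate and the alkenes when buffered.

Step 15
Reactants: 21 (3R,4R,5S)-4-[(R)-acetoxy(RA)methyl]-4-hydroxy-5-(hydroxymethyl)-3-methyloxolan-2-one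
Product: 22 (2R,3R,4R)-3-[(R)-acetoxy(RA)methyl]-3-hydroxy-4-methyl-5-oxooxolane-2-carbaldehyde
Conditions: Dess–Martin periodinane, NaHCO3, CH2Cl2, 0 °C
Reagents that add atoms: none
Why: Buffered Dess–Martin oxidation of the only primary alcohol gives the C6 aldehyde without base, so C7 is not epimerised and the tertiary alcohol is untouched.

Step 16
Reactants: 22 (2R,3R,4R)-3-[(R)-acetoxy(RA)methyl]-3-hydroxy-4-methyl-5-oxooxolane-2-carbaldehyde
Product: 23 (3R,4R,5S)-4-[(R)-acetoxy(RA)methyl]-4-hydroxy-5-[(1R)-1-hydroxy-2-methylidenebut-3-en-1-yl]-3-methyloxolan-2-one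
Conditions: diisopropyl (4S,5S)-2-(buta-2,3-dien-1-yl)-1,3,2-dioxaborolane-4,5-dicarboxylate (2 equiv), 4 Å MS, toluene, −78 °C; aq. NaHCO3
Reagents that add atoms: diisopropyl (4S,5S)-2-(buta-2,3-dien-1-yl)-1,3,2-dioxaborolane-4,5-dicarboxylate (C=C=CCB1O[C@H](C(=O)OC(C)C)[C@@H](C(=O)OC(C)C)O1)
Why: Homoallenylboration (allylboration-type addition through a chair six-membered transition state, the central allene carbon bonding to C6) gives the buta-1,3-dien-2-yl carbinol, and the (S,S)-tartrate reagent overrides the Cornforth preference of this α-alkoxy aldehyde to give the 6,7-syn (6R) alcohol, as the (S,S)-allyl reagent does with the analogous glyceraldehyde acetonide.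

Step 17
Reactants: 23 (3R,4R,5S)-4-[(R)-acetoxy(RA)methyl]-4-hydroxy-5-[(1R)-1-hydroxy-2-methylidenebut-3-en-1-yl]-3-methyloxolan-2-one
Product: 24 (3R,4R,5R)-4-[(R)-acetoxy(RA)methyl]-5-[(1S)-1-chloro-2-methylidenebut-3-en-1-yl]-4-hydroxy-3-methyloxolan-2-one
Conditions: Cl3CC(O)CCl3, PPh3, 2,6-di-tert-butylpyridine, CH2Cl2, −20 → 0 °C
Reagents that add atoms: hexachloroacetone (ClC(Cl)(Cl)C(=O)C(Cl)(Cl)Cl)
Why: Appel-type deoxychlorination with hexachloroacetone and PPh3 converts allylic alcohols into unrearranged chlorides by SN2 attack on the oxyphosphonium salt, so C6 is inverted to the target configuration while the tertiary C8 hydroxyl cannot react.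

Step 18
Reactants: 24 (3R,4R,5R)-4-[(R)-acetoxy(RA)methyl]-5-[(1S)-1-chloro-2-methylidenebut-3-en-1-yl]-4-hydroxy-3-methyloxolan-2-one
Product: 25 (1S,2R,6S,7R,8R,9R,10S,11R,12S,17R)-9-acetoxy-12-(tert-butyldimethylsilyloxy)-6-chloro-8-hydroxy-2-(triethylsilyloxy)briarane-3Z,5(16),13-triene 19→7-lactone
Conditions: second-generation Grubbs catalyst [RuCl2(=CHPh)(PCy3)(H2IMes)] (10 mol %), toluene (1 mM), 80 °C
Reagents that add atoms: none
Why: Ring-closing metathesis between the C2 vinyl group and the terminal vinyl of the diene (the 1,1-disubstituted C5=C16 and the ring-A cyclohexene are too hindered to compete) closes the ten-membered ring, and ring strain enforces the Z C3=C4 alkene.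

Step 19
Reactants: 25 (1S,2R,6S,7R,8R,9R,10S,11R,12S,17R)-9-acetoxy-12-(tert-butyldimethylsilyloxy)-6-chloro-8-hydroxy-2-(triethylsilyloxy)briarane-3Z,5(16),13-triene 19→7-lactone
Product: 26 (1S,2R,6S,7R,8R,9R,10S,11R,12S,17R)-9-acetoxy-12-(tert-butyldimethylsilyloxy)-6-chloro-2,8-dihydroxybriarane-3Z,5(16),13-triene 19→7-lactone
Conditions: HF·pyridine, pyridine, THF, 0 °C
Reagents that add atoms: none
Why: Selective desilylation: the triethylsilyl ether is cleaved by buffered fluoride much faster than the hindered tert-butyldimethylsilyl ether, and the allylic chloride and acetate survive.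

Step 20
Reactants: 26 (1S,2R,6S,7R,8R,9R,10S,11R,12S,17R)-9-acetoxy-12-(tert-butyldimethylsilyloxy)-6-chloro-2,8-dihydroxybriarane-3Z,5(16),13-triene 19→7-lactone
Product: 27 (1S,2S,3S,4R,6S,7R,8R,9R,10S,11R,12S,17R)-9-acetoxy-12-(tert-butyldimethylsilyloxy)-6-chloro-3,4-epoxy-2,8-dihydroxybriarane-5(16),13-diene 19→7-lactone
Conditions: VO(acac)2 (5 mol %), tBuOOH, CH2Cl2, 0 °C
Reagents that add atoms: tert-butyl hydroperoxide (CC(C)(C)OO)
Why: Vanadium-catalysed hydroxyl-directed epoxidation touches only the alkene allylic to the free C2 hydroxyl (C3=C4), and in a medium-ring Z-allylic alcohol the vanadate delivers oxygen to the alkene face syn to the carbinol, giving the cis (2α-OH, 3,4-α-epoxide) relationship of the target.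

Step 21
Reactants: 27 (1S,2S,3S,4R,6S,7R,8R,9R,10S,11R,12S,17R)-9-acetoxy-12-(tert-butyldimethylsilyloxy)-6-chloro-3,4-epoxy-2,8-dihydroxybriarane-5(16),13-diene 19→7-lactone
Product: 28 (1S,2S,3R,4R,6S,7R,8R,9R,10S,11R,12S,17R)-2,9-diacetoxy-12-(tert-butyldimethylsilyloxy)-6-chloro-3,4-epoxy-8-hydroxybriarane-5(16),13-diene 19→7-lactone
Conditions: Ac2O, Et3N, DMAP, CH2Cl2, 25 °C
Reagents that add atoms: acetic anhydride (CC(=O)OC(C)=O)
Why: Acetylation of the secondary C2 hydroxyl; the tertiary C8 hydroxyl stays free, as it does in the first acetylation.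

Step 22
Reactants: 28 (1S,2S,3R,4R,6S,7R,8R,9R,10S,11R,12S,17R)-2,9-diacetoxy-12-(tert-butyldimethylsilyloxy)-6-chloro-3,4-epoxy-8-hydroxybriarane-5(16),13-diene 19→7-lactone
Product: 29 (1R,2S,3R,4R,6S,7R,8R,9R,10S,11R,12R,13R,14R,17R)-2,9-diacetoxy-12-(tert-butyldimethylsilyloxy)-6-chloro-3,4:13,14-diepoxy-8-hydroxybriar-5(16)-ene 19→7-lactone
Conditions: mCPBA, Na2HPO4, CH2Cl2, 0 °C
Reagents that add atoms: 3-chloroperoxybenzoic acid (OOC(=O)c1cccc(Cl)c1)
Why: Prilezhaev epoxidation: in the trans-fused bicycle the β face of C13=C14 is shielded by the axial Me-15 and the O12 silyl ether, so the peracid attacks from the α face (anti to O12), while C5=C16 is deactivated by the vinyl epoxide and the allylic chloride.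

Step 23
Reactants: 29 (1R,2S,3R,4R,6S,7R,8R,9R,10S,11R,12R,13R,14R,17R)-2,9-diacetoxy-12-(tert-butyldimethylsilyloxy)-6-chloro-3,4:13,14-diepoxy-8-hydroxybriar-5(16)-ene 19→7-lactone
Product: 30 CNP0141778.2
Conditions: HF·pyridine, pyridine, THF, 0 → 25 °C
Reagents that add atoms: none
Why: Buffered fluoride desilylation frees the 12β-hydroxyl under non-basic conditions, so no Payne rearrangement of the trans epoxy alcohol and no acetate migration can occur.

**Compound list**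

1 | ethyl (2E)-3-methyl-4-oxobut-2-enoate | CCOC(=O)/C=C(\C)C=O | starting material
2 | (1E)-3-(tert-butyldimethylsilyloxy)-N,N-dimethylbuta-1,3-dien-1-amine | CN(C)/C=C/C(=C)O[Si](C)(C)C(C)(C)C | starting material
3 | ethyl (1S,2R,3S)-5-(tert-butyldimethylsilyloxy)-3-(dimethylamino)-2-formyl-2-methylcyclohex-4-ene-1-carboxylate | O=C[C@]1(C)[C@H](CC(O[Si](C)(C)C(C)(C)C)=C[C@@H]1N(C)C)C(=O)OCC | intermediate
4 | ethyl (1S,2S)-2-formyl-2-methyl-5-oxocyclohex-3-ene-1-carboxylate | O=C[C@]1(C)[C@H](CC(=O)C=C1)C(=O)OCC | intermediate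
5 | ethyl (1S,2S)-2-[(1R)-1-hydroxyprop-2-en-1-yl]-2-methyl-5-oxocyclohex-3-ene-1-carboxylate | C=C[C@@H](O)[C@]1(C)[C@H](CC(=O)C=C1)C(=O)OCC | intermediate
6 | ethyl (1S,2S)-2-methyl-5-oxo-2-[(1R)-1-(triethylsilyloxy)prop-2-en-1-yl]cyclohex-3-ene-1-carboxylate | C=C[C@@H](O[Si](CC)(CC)CC)[C@]1(C)[C@H](CC(=O)C=C1)C(=O)OCC | intermediate
7 | ethyl (1S,2S,6S)-2,6-dimethyl-5-oxo-2-[(1R)-1-(triethylsilyloxy)prop-2-en-1-yl]cyclohex-3-ene-1-carboxylate (11α-methyl epimer) | C=C[C@@H](O[Si](CC)(CC)CC)[C@]1(C)[C@H]([C@H](C)C(=O)C=C1)C(=O)OCC | intermediate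
8 | ethyl (1S,2S,6R)-2,6-dimethyl-5-oxo-2-[(1R)-1-(triethylsilyloxy)prop-2-en-1-yl]cyclohex-3-ene-1-carboxylate | C=C[C@@H](O[Si](CC)(CC)CC)[C@]1(C)[C@H]([C@@H](C)C(=O)C=C1)C(=O)OCC | intermediate
9 | ethyl (1S,2S,5S,6R)-5-hydroxy-2,6-dimethyl-2-[(1R)-1-(triethylsilyloxy)prop-2-en-1-yl]cyclohex-3-ene-1-carboxylate | C=C[C@@H](O[Si](CC)(CC)CC)[C@]1(C)[C@H]([C@@H](C)[C@@H](O)C=C1)C(=O)OCC | intermediate
10 | ethyl (1S,2S,5S,6R)-5-(tert-butyldimethylsilyloxy)-2,6-dimethyl-2-[(1R)-1-(triethylsilyloxy)prop-2-en-1-yl]cyclohex-3-ene-1-carboxylate | C=C[C@@H](O[Si](CC)(CC)CC)[C@]1(C)[C@H]([C@@H](C)[C@@H](O[Si](C)(C)C(C)(C)C)C=C1)C(=O)OCC | intermediate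
11 | (1S,2S,5S,6R)-5-(tert-butyldimethylsilyloxy)-2,6-dimethyl-2-[(1R)-1-(triethylsilyloxy)prop-2-en-1-yl]cyclohex-3-ene-1-carbaldehyde | C=C[C@@H](O[Si](CC)(CC)CC)[C@]1(C)[C@H]([C@@H](C)[C@@H](O[Si](C)(C)C(C)(C)C)C=C1)C=O | intermediate
12 | methyl (2S)-oxirane-2-carboxylate | COC(=O)[C@@H]1CO1 | starting material
13 | methyl (2S)-2-hydroxy-3-[(4-methoxybenzyl)oxy]propanoate | COC(=O)[C@@H](O)COCc1ccc(OC)cc1 | intermediate
14 | methyl (2S)-3-[(4-methoxybenzyl)oxy]-2-(propanoyloxy)propanoate | CCC(=O)O[C@@H](COCc1ccc(OC)cc1)C(=O)OC | intermediate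
15 | (5S)-4-hydroxy-5-{[(4-methoxybenzyl)oxy]methyl}-3-methylfuran-2(5H)-one | CC1=C(O)[C@H](COCc2ccc(OC)cc2)OC1=O | intermediate
16 | (2S)-2-{[(4-methoxybenzyl)oxy]methyl}-4-methyl-5-oxo-2,5-dihydrofuran-3-yl trifluoromethanesulfonate | CC1=C(OS(=O)(=O)C(F)(F)F)[C@H](COCc2ccc(OC)cc2)OC1=O | intermediate
17 | (5R)-4-[(R)-hydroxy(RA)methyl]-5-{[(4-methoxybenzyl)oxy]methyl}-3-methylfuran-2(5H)-one | C=C[C@@H](O[Si](CC)(CC)CC)[C@]1(C)[C@H]([C@@H](C)[C@@H](O[Si](C)(C)C(C)(C)C)C=C1)[C@@H](O)C1=C(C)C(=O)O[C@H]1COCc1ccc(OC)cc1 | intermediate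
18 | cyclic phenylboronate of 19 (2-phenyl-1,3,2-dioxaborolane spanning O8 and O9; 7S,8R,9R,17R) | C=C[C@@H](O[Si](CC)(CC)CC)[C@]1(C)[C@H]([C@@H](C)[C@@H](O[Si](C)(C)C(C)(C)C)C=C1)[C@H]2OB(c3ccccc3)O[C@]23[C@@H](C)C(=O)O[C@H]3COCc3ccc(OC)cc3 | intermediate
19 | (3R,4R,5S)-4-hydroxy-4-[(R)-hydroxy(RA)methyl]-5-{[(4-methoxybenzyl)oxy]methyl}-3-methyloxolan-2-one | C=C[C@@H](O[Si](CC)(CC)CC)[C@]1(C)[C@H]([C@@H](C)[C@@H](O[Si](C)(C)C(C)(C)C)C=C1)[C@@H](O)[C@]2(O)[C@@H](C)C(=O)O[C@H]2COCc2ccc(OC)cc2 | intermediate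
20 | (3R,4R,5S)-4-[(R)-acetoxy(RA)methyl]-4-hydroxy-5-{[(4-methoxybenzyl)oxy]methyl}-3-methyloxolan-2-one | C=C[C@@H](O[Si](CC)(CC)CC)[C@]1(C)[C@H]([C@@H](C)[C@@H](O[Si](C)(C)C(C)(C)C)C=C1)[C@@H](OC(C)=O)[C@]2(O)[C@@H](C)C(=O)O[C@H]2COCc2ccc(OC)cc2 | intermediate
21 | (3R,4R,5S)-4-[(R)-acetoxy(RA)methyl]-4-hydroxy-5-(hydroxymethyl)-3-methyloxolan-2-one | C=C[C@@H](O[Si](CC)(CC)CC)[C@]1(C)[C@H]([C@@H](C)[C@@H](O[Si](C)(C)C(C)(C)C)C=C1)[C@@H](OC(C)=O)[C@]2(O)[C@@H](C)C(=O)O[C@H]2CO | intermediate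
22 | (2R,3R,4R)-3-[(R)-acetoxy(RA)methyl]-3-hydroxy-4-methyl-5-oxooxolane-2-carbaldehyde | C=C[C@@H](O[Si](CC)(CC)CC)[C@]1(C)[C@H]([C@@H](C)[C@@H](O[Si](C)(C)C(C)(C)C)C=C1)[C@@H](OC(C)=O)[C@]2(O)[C@@H](C)C(=O)O[C@H]2C=O | intermediate
23 | (3R,4R,5S)-4-[(R)-acetoxy(RA)methyl]-4-hydroxy-5-[(1R)-1-hydroxy-2-methylidenebut-3-en-1-yl]-3-methyloxolan-2-one | C=C[C@@H](O[Si](CC)(CC)CC)[C@]1(C)[C@H]([C@@H](C)[C@@H](O[Si](C)(C)C(C)(C)C)C=C1)[C@@H](OC(C)=O)[C@]2(O)[C@@H](C)C(=O)O[C@H]2[C@H](O)C(=C)C=C | intermediate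
24 | (3R,4R,5R)-4-[(R)-acetoxy(RA)methyl]-5-[(1S)-1-chloro-2-methylidenebut-3-en-1-yl]-4-hydroxy-3-methyloxolan-2-one | C=C[C@@H](O[Si](CC)(CC)CC)[C@]1(C)[C@H]([C@@H](C)[C@@H](O[Si](C)(C)C(C)(C)C)C=C1)[C@@H](OC(C)=O)[C@]2(O)[C@@H](C)C(=O)O[C@H]2[C@@H](Cl)C(=C)C=C | intermediate
25 | (1S,2R,6S,7R,8R,9R,10S,11R,12S,17R)-9-acetoxy-12-(tert-butyldimethylsilyloxy)-6-chloro-8-hydroxy-2-(triethylsilyloxy)briarane-3Z,5(16),13-triene 19→7-lactone | C=C1/C=C\[C@@H](O[Si](CC)(CC)CC)[C@]2(C)[C@H]([C@@H](C)[C@@H](O[Si](C)(C)C(C)(C)C)C=C2)[C@@H](OC(C)=O)[C@]2(O)[C@@H](C)C(=O)O[C@H]2[C@H]1Cl | intermediate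
26 | (1S,2R,6S,7R,8R,9R,10S,11R,12S,17R)-9-acetoxy-12-(tert-butyldimethylsilyloxy)-6-chloro-2,8-dihydroxybriarane-3Z,5(16),13-triene 19→7-lactone | C=C1/C=C\[C@@H](O)[C@]2(C)[C@H]([C@@H](C)[C@@H](O[Si](C)(C)C(C)(C)C)C=C2)[C@@H](OC(C)=O)[C@]2(O)[C@@H](C)C(=O)O[C@H]2[C@H]1Cl | intermediate
27 | (1S,2S,3S,4R,6S,7R,8R,9R,10S,11R,12S,17R)-9-acetoxy-12-(tert-butyldimethylsilyloxy)-6-chloro-3,4-epoxy-2,8-dihydroxybriarane-5(16),13-diene 19→7-lactone | C=C1[C@H]2O[C@H]2[C@@H](O)[C@]2(C)[C@H]([C@@H](C)[C@@H](O[Si](C)(C)C(C)(C)C)C=C2)[C@@H](OC(C)=O)[C@]2(O)[C@@H](C)C(=O)O[C@H]2[C@H]1Cl | intermediate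
28 | (1S,2S,3R,4R,6S,7R,8R,9R,10S,11R,12S,17R)-2,9-diacetoxy-12-(tert-butyldimethylsilyloxy)-6-chloro-3,4-epoxy-8-hydroxybriarane-5(16),13-diene 19→7-lactone | C=C1[C@H]2O[C@H]2[C@@H](OC(C)=O)[C@]2(C)[C@H]([C@@H](C)[C@@H](O[Si](C)(C)C(C)(C)C)C=C2)[C@@H](OC(C)=O)[C@]2(O)[C@@H](C)C(=O)O[C@H]2[C@H]1Cl | intermediate
29 | (1R,2S,3R,4R,6S,7R,8R,9R,10S,11R,12R,13R,14R,17R)-2,9-diacetoxy-12-(tert-butyldimethylsilyloxy)-6-chloro-3,4:13,14-diepoxy-8-hydroxybriar-5(16)-ene 19→7-lactone | C=C1[C@H]2O[C@H]2[C@@H](OC(C)=O)[C@]2(C)[C@H]([C@@H](C)[C@@H](O[Si](C)(C)C(C)(C)C)[C@@H]3O[C@@H]32)[C@@H](OC(C)=O)[C@]2(O)[C@@H](C)C(=O)O[C@H]2[C@H]1Cl | intermediate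
30 | CNP0141778.2: (1R,2S,3R,4R,6S,7R,8R,9R,10S,11R,12R,13S,14R,17R)-2,9-diacetoxy-6-chloro-3,4:13,14-diepoxy-8,12-dihydroxybriar-5(16)-ene 19→7-lactone | C=C1[C@H]2O[C@H]2[C@@H](OC(C)=O)[C@]2(C)[C@H]([C@@H](C)[C@@H](O)[C@@H]3O[C@@H]32)[C@@H](OC(C)=O)[C@]2(O)[C@@H](C)C(=O)O[C@H]2[C@H]1Cl | target

**Step count and risks**

Total step count: 23. Longest linear sequence: 19 steps (steps 1–6 and 11–23, from 1 and 2); the butenolide triflate 16 is made in 4 steps (7–10).

The three steps most likely to fail: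

Step 12 (the proposed new oxa-Michael addition; the tetrasubstituted acceptor may be too unreactive or the adduct may revert). The fallback uses known chemistry, sets out from 17 and returns at 19. Compound 17 is treated with tBuOOLi (from tBuOOH and n-BuLi, THF, −20 °C); the lithium alkoxide of the C9 hydroxyl guides the peroxide to its own face of the butenolide (hydroxyl-directed nucleophilic epoxidation of a γ-hydroxy enoate) and gives the 8,17-epoxy lactone F1. SmI2 (THF/MeOH, −78 °C) then cleaves the C17–O bond of this α,β-epoxy lactone, the known reductive opening to a β-hydroxy ester, and after equilibration of C17 with DBU the product is diol 19.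

Step 16 (mismatched double stereodifferentiation with a freshly made boronate; the Cornforth preference of aldehyde 22 may win). The fallback sets the C6 configuration by reduction instead of addition, sets out from 22 and returns at 23. Indium powder and 1,4-dibromobut-2-yne (THF/H2O, 25 °C, the known Barbier-type butadien-2-ylation) give the dienyl carbinol mainly as the 6S-epimeric carbinol F2. Dess–Martin oxidation gives the cross-conjugated dienone F3, which is kept cold and used at once because 2-acyl dienes dimerise. Me4NBH(OAc)3 (MeCN/AcOH, −30 °C) binds the free C8 hydroxyl and delivers hydride within the complex (1,3-anti reduction of a β-hydroxy ketone), which gives 23.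

Step 18 (closure of a strained ten-membered diene ring; oligomers or attack on the allylic chloride may compete). The fallback closes the ring before the chlorine is introduced, sets out from 23 and returns at 25. Ring-closing metathesis of the free dienyl carbinol 23 with the second-generation Hoveyda–Grubbs catalyst [RuCl2(=CH-C6H4-2-OiPr)(H2IMes)] (toluene, 1 mM, 80 °C) gives the macrocyclic 6R alcohol F4; its hydroxyl group can hold the ruthenium carbene next to the diene and the substrate carries no allylic chloride. Hexachloroacetone and PPh3 then convert F4 with inversion at C6 into 25.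

**Further compounds**

F1 | step 12 | 8,17-epoxide of 17 (epoxide oxygen on the face of the C9 hydroxyl; fused α,β-epoxy γ-lactone) | C=C[C@@H](O[Si](CC)(CC)CC)[C@]1(C)[C@H]([C@@H](C)[C@@H](O[Si](C)(C)C(C)(C)C)C=C1)[C@@H](O)[C@@]23O[C@@]3(C)C(=O)O[C@H]2COCc2ccc(OC)cc2
F2 | step 16 | (3R,4R,5S)-4-[(R)-acetoxy(RA)methyl]-4-hydroxy-5-[(1S)-1-hydroxy-2-methylidenebut-3-en-1-yl]-3-methyloxolan-2-one (6-epimer of 23) | C=C[C@@H](O[Si](CC)(CC)CC)[C@]1(C)[C@H]([C@@H](C)[C@@H](O[Si](C)(C)C(C)(C)C)C=C1)[C@@H](OC(C)=O)[C@]2(O)[C@@H](C)C(=O)O[C@H]2[C@@H](O)C(=C)C=C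
F3 | step 16 | (3R,4R,5R)-4-[(R)-acetoxy(RA)methyl]-4-hydroxy-3-methyl-5-(2-methylidenebut-3-enoyl)oxolan-2-one (C6 dienone) | C=C[C@@H](O[Si](CC)(CC)CC)[C@]1(C)[C@H]([C@@H](C)[C@@H](O[Si](C)(C)C(C)(C)C)C=C1)[C@@H](OC(C)=O)[C@]2(O)[C@@H](C)C(=O)O[C@H]2C(=O)C(=C)C=C
F4 | step 18 | (1S,2R,6R,7S,8R,9R,10S,11R,12S,17R)-9-acetoxy-12-(tert-butyldimethylsilyloxy)-6,8-dihydroxy-2-(triethylsilyloxy)briarane-3Z,5(16),13-triene 19→7-lactone | C=C1/C=C\[C@@H](O[Si](CC)(CC)CC)[C@]2(C)[C@H]([C@@H](C)[C@@H](O[Si](C)(C)C(C)(C)C)C=C2)[C@@H](OC(C)=O)[C@]2(O)[C@@H](C)C(=O)O[C@H]2[C@@H]1O
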